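**Strategy.** Each ring of this C2-symmetric bis(hydroxyquinone) (quinone numbering: C1 and C4 carbonyl, C2 OH, C3 tether, C5 OMe, C6 methyl) is a fully substituted 1,2,4,5-tetraoxygenated benzene whose methoxy carbon C5 and hydroxy carbon C2 are para, the signature of a Dötz benzannulation. Both rings are therefore built in one operation from a tetradecane-tethered bis[methoxycarbene–Cr(CO)5] complex and 1-(triisopropylsilyloxy)propyne. The carbene carbon becomes C5, a CO ligand C2, the alkyne C6 and C1, and the α-(methoxymethoxy)alkenyl unit C4 and C3. Alkyne insertion forges the C5–C6 bond and 6π-closure completes each arene with OMe and OH already differentiated. Desilylation, acetal cleavage and air oxidation finish.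

Key step: step 5

Remark: the target is made as the 2-hydroxy-1,4-benzoquinone tautomer shown; in the SMILES of 15 the two π-bound Cr(CO)3 units are written as separate fragments, and 4 is drawn in its γ-lithio form.

Step 1
Reactants: 1 allyl alcohol (prop-2-en-1-ol)
Product: 2 allyl methoxymethyl ether [3-(methoxymethoxy)prop-1-ene]
Conditions: MeOCH2Cl, i-Pr2NEt, CH2Cl2, 0 °C to rt
Reagents that add atoms: chloromethyl methyl ether, COCCl
Why: O-alkylation of a primary alcohol with the reactive α-chloro ether under amine base (methoxymethyl ether formation) is routine and creates no stereocenter.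

Step 2
Reactants: 2 allyl methoxymethyl ether (2.4 equiv); 3 1,12-dibromododecane
Product: 5 (1Z,17Z)-1,18-bis(methoxymethoxy)octadeca-1,17-diene, via Z-oxyallyl lithium 4 (not isolated)
Conditions: s-BuLi (2.4 equiv), THF, −78 °C; then 3, −78 to −30 °C
Reagents that add atoms: none
Why: s-BuLi removes the allylic hydrogen next to oxygen to give a chelated, Z-configured oxyallyl lithium that primary bromides should alkylate mainly at the γ-carbon (alkylation of metalated allyl ethers as homoenolate equivalents), so both ends of 3 should deliver Z enol ethers and the tether reaches fourteen methylenes.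

Step 3
Reactants: 5 (1Z,17Z)-1,18-bis(methoxymethoxy)octadeca-1,17-diene; 6 hexacarbonylchromium Cr(CO)6 (2.2 equiv)
Product: 9 bis(pentacarbonylchromium) complex of (2Z,18Z)-1,20-dimethoxy-2,19-bis(methoxymethoxy)icosa-2,18-diene-1,20-diylidene, via dilithio bis(enol ether) 7 (not isolated), via dilithium bis(acyl chromate) 8 (not isolated)
Conditions: s-BuLi (2.5 equiv), TMEDA, THF, −78 to −50 °C; Cr(CO)6 (2.2 equiv), THF, −78 to 0 °C; solvent switch, Me3OBF4 (2.4 equiv), CH2Cl2, 0 °C
Reagents that add atoms: trimethyloxonium tetrafluoroborate (2.4 equiv), C[O+](C)C.F[B-](F)(F)F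
Why: The acetal oxygen should direct vinylic α-lithiation of each Z enol ether with retention of geometry, each of the two vinyllithium termini should add to a CO ligand of its own equivalent of Cr(CO)6, and O-methylation of both acyl chromate oxygens by the oxonium salt (one methyl transferred per oxonium ion) completes a two-fold standard Fischer carbene synthesis.

Step 4
Reactants: 10 propyne
Product: 13 triisopropyl(prop-1-yn-1-yloxy)silane, via prop-1-ynyllithium 11 (not isolated), via lithium prop-1-yn-1-olate 12 (not isolated)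
Conditions: n-BuLi, THF, −78 °C; t-BuOOLi (from t-BuOOH, LiN(SiMe3)2), −78 to 0 °C; i-Pr3SiOTf, −78 °C to rt
Reagents that add atoms: tert-butyl hydroperoxide, CC(C)(C)OO; triisopropylsilyl trifluoromethanesulfonate, CC(C)[Si](OS(=O)(=O)C(F)(F)F)(C(C)C)C(C)C
Why: Oxygen transfer from lithium tert-butyl peroxide to the lithium acetylide should give the ynolate (acetylide oxidation to an ynolate), which the bulky silyl triflate traps on oxygen as a stable siloxyalkyne.

Step 5
Reactants: 9 tethered bis(methoxycarbene) bis(pentacarbonylchromium) complex; 13 triisopropyl(prop-1-yn-1-yloxy)silane (3 equiv)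
Product: 16 6,6'-(tetradecane-1,14-diyl)bis[4-methoxy-5-(methoxymethoxy)-3-methyl-2-(triisopropylsilyloxy)phenol], via bis(siloxydienylcarbene) insertion complex 14 (not isolated), via bis(tricarbonylchromium) arene complex 15 (not isolated)
Conditions: THF, 50 °C, Ar; then air, EtOAc, rt
Reagents that add atoms: none
Why: Thermal loss of one CO from each carbene terminus should let 13 insert into the Cr=C bond, the electrophilic methoxycarbene carbon bonding to the nucleophilic methyl-bearing alkyne carbon (this forges the C5(OMe)–C6(CH3) bond) to give the siloxy-stabilised dienylcarbene 14, after which CO insertion gives a chromium-bound dienylketene that cyclises onto the enol-ether β-carbon and tautomerises to the phenol complex 15, freed as 16 by air. The closest known reaction type is the Dötz benzannulation of alkenyl(alkoxy)carbene chromium complexes with oxygen-substituted alkynes, here run at both ends of one tether. Each benzene ring is closed as a six-membered carbocycle by a thermal 6π-electrocyclisation of the dienylketene (formal [3+2+1] assembly of alkenylcarbene, alkyne and CO), and no stereocenter is created. The step needs one alkyne orientation, with the siloxy carbon next to the CO-derived carbinol carbon, and this is secured by the ynol-ether polarisation that leaves the oxygen-stabilised carbene on chromium and by the bulk of the triisopropylsilyloxy group, which is kept away from the former carbene carbon. Phenol formation rather than five-ring or furan products is favoured by the alkenyl (not aryl) carbene and the coordinating solvent, and the methoxy (from the carbene) and hydroxy (from CO) groups emerge para and already differentiated.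

Step 6
Reactants: 16 6,6'-(tetradecane-1,14-diyl)bis[4-methoxy-5-(methoxymethoxy)-3-methyl-2-(triisopropylsilyloxy)phenol]
Product: 19 3,3'-(tetradecane-1,14-diyl)bis(2-hydroxy-5-methoxy-6-methylcyclohexa-2,5-diene-1,4-dione), via bis(catechol) 17 (not isolated), via bis(benzene-1,2,4-triol) 18 (not isolated)
Conditions: Bu4NF, THF, 0 °C, Ar; then 3 M HCl aq., 45 °C, Ar; then air, pH 7 phosphate buffer, rt
Reagents that add atoms: none
Why: Fluoride should cleave the aryl silyl ethers, aqueous acid should hydrolyse the aryl methoxymethyl acetals (the fully substituted rings cannot be attacked by the liberated formaldehyde), and the resulting 1,2,4-triol units should autoxidise to the 2-hydroxy-1,4-benzoquinones, the C5 methoxy group blocking any other para-quinone (deprotection followed by hydroquinone autoxidation).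

**Compound list**

1 | prop-2-en-1-ol (allyl alcohol) | C=CCO | starting material
2 | 3-(methoxymethoxy)prop-1-ene (allyl methoxymethyl ether) | C=CCOCOC | intermediate
3 | 1,12-dibromododecane | BrCCCCCCCCCCCCBr | starting material
4 | (Z)-3-lithio-1-(methoxymethoxy)prop-1-ene (Z-oxyallyl lithium, γ-lithio form) | [Li]C/C=C\OCOC | intermediate
5 | (1Z,17Z)-1,18-bis(methoxymethoxy)octadeca-1,17-diene | COCO/C=C\CCCCCCCCCCCCCC/C=C\OCOC | intermediate
6 | hexacarbonylchromium Cr(CO)6 | O=C=[Cr](=C=O)(=C=O)(=C=O)(=C=O)=C=O | starting material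
7 | (1Z,17Z)-1,18-dilithio-1,18-bis(methoxymethoxy)octadeca-1,17-diene | [Li]/C(OCOC)=C/CCCCCCCCCCCCCC/C=C(/[Li])OCOC | intermediate
8 | dilithium bis(acyl pentacarbonylchromate) of (2Z,18Z)-2,19-bis(methoxymethoxy)icosa-2,18-diene-1,20-dioyl | [Li]OC(=[Cr](=C=O)(=C=O)(=C=O)(=C=O)=C=O)/C(OCOC)=C/CCCCCCCCCCCCCC/C=C(/C(O[Li])=[Cr](=C=O)(=C=O)(=C=O)(=C=O)=C=O)OCOC | intermediate
9 | [(2Z,18Z)-1,20-dimethoxy-2,19-bis(methoxymethoxy)icosa-2,18-diene-1,20-diylidene]bis(pentacarbonylchromium) | COC(=[Cr](=C=O)(=C=O)(=C=O)(=C=O)=C=O)/C(OCOC)=C/CCCCCCCCCCCCCC/C=C(/C(OC)=[Cr](=C=O)(=C=O)(=C=O)(=C=O)=C=O)OCOC | intermediate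
10 | propyne | CC#C | starting material
11 | prop-1-ynyllithium | CC#C[Li] | intermediate
12 | lithium prop-1-yn-1-olate | CC#CO[Li] | intermediate
13 | triisopropyl(prop-1-yn-1-yloxy)silane | CC#CO[Si](C(C)C)(C(C)C)C(C)C | intermediate
14 | bis(siloxydienylcarbene) tetracarbonylchromium insertion complex (each end: (CO)4Cr=C(OSi-i-Pr3)–C(CH3)=C(OCH3)–C(OCH2OCH3)=CH–tether) | O=C=[Cr](=C=O)(=C=O)(=C=O)=C(O[Si](C(C)C)(C(C)C)C(C)C)/C(C)=C(OC)\C(OCOC)=C\CCCCCCCCCCCCCC/C=C(OCOC)/C(OC)=C(C)\C(O[Si](C(C)C)(C(C)C)C(C)C)=[Cr](=C=O)(=C=O)(=C=O)=C=O | intermediate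
15 | bis(tricarbonylchromium) η6-arene complex of 16 | COc1c(C)c(O[Si](C(C)C)(C(C)C)C(C)C)c(O)c(CCCCCCCCCCCCCCc2c(O)c(O[Si](C(C)C)(C(C)C)C(C)C)c(C)c(OC)c2OCOC)c1OCOC.O=C=[Cr](=C=O)=C=O.O=C=[Cr](=C=O)=C=O | intermediate
16 | 6,6'-(tetradecane-1,14-diyl)bis[4-methoxy-5-(methoxymethoxy)-3-methyl-2-(triisopropylsilyloxy)phenol] | COc1c(C)c(O[Si](C(C)C)(C(C)C)C(C)C)c(O)c(CCCCCCCCCCCCCCc2c(O)c(O[Si](C(C)C)(C(C)C)C(C)C)c(C)c(OC)c2OCOC)c1OCOC | intermediate
17 | 6,6'-(tetradecane-1,14-diyl)bis[4-methoxy-5-(methoxymethoxy)-3-methylbenzene-1,2-diol] | COc1c(C)c(O)c(O)c(CCCCCCCCCCCCCCc2c(O)c(O)c(C)c(OC)c2OCOC)c1OCOC | intermediate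
18 | 3,3'-(tetradecane-1,14-diyl)bis(5-methoxy-6-methylbenzene-1,2,4-triol) | COc1c(C)c(O)c(O)c(CCCCCCCCCCCCCCc2c(O)c(O)c(C)c(OC)c2O)c1O | intermediate
19 | 3,3'-(tetradecane-1,14-diyl)bis(2-hydroxy-5-methoxy-6-methylcyclohexa-2,5-diene-1,4-dione) | COC1=C(C)C(=O)C(O)=C(CCCCCCCCCCCCCCC2=C(O)C(=O)C(C)=C(OC)C2=O)C1=O | target

**Totals and risks**

Total step count: 6. Longest linear sequence: 5 steps (steps 1, 2, 3, 5 and 6; step 4 supplies the alkyne for the convergent key step).

Steps most likely to fail:

Step 5. The cascade may stall at the oxygen-stabilised insertion carbene, or the ketene may be captured by excess ynol ether instead of cyclising. Regiocontrol of alkyne uptake may erode, and one of the two termini may stay unreacted. The fallback sets out from 9 and returns at 17. Benzannulation of 9 with the electron-neutral 4,4,5,5-tetramethyl-2-(prop-1-yn-1-yl)-1,3,2-dioxaborolane (THF, 55 °C; then air), in which the boryl group acts as the large alkyne substituent and should end next to the new hydroxyl, would give the bis(arylboronate) 6,6'-(tetradecane-1,14-diyl)bis[4-methoxy-5-(methoxymethoxy)-3-methyl-2-(4,4,5,5-tetramethyl-1,3,2-dioxaborolan-2-yl)phenol] F1. Oxidation of both C–B bonds with NaBO3·4H2O (THF/H2O, rt, Ar) would give bis(catechol) 17, which is then taken through the acid and air stages of step 6.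

Step 3. Two-fold vinylic lithiation may stay incomplete (competing allylic deprotonation, aggregation of the dilithio species) and be followed by partial acylation, leaving mono- and bis-carbene mixtures that do not survive separation. The fallback sets out from 2 and returns at 16, doing the carbene chemistry on a monofunctional substrate and joining the halves late. Lithiated 2 (s-BuLi, THF, −78 °C) would be γ-alkylated with 7-bromohept-1-ene to give (1Z)-1-(methoxymethoxy)deca-1,9-diene F2. Vinylic lithiation with excess s-BuLi/TMEDA, addition to Cr(CO)6 and methylation with Me3OBF4 would give pentacarbonyl[(2Z)-1-methoxy-2-(methoxymethoxy)undeca-2,10-dien-1-ylidene]chromium F3. Benzannulation with 13 (THF, 50 °C; then air) would give 4-methoxy-3-(methoxymethoxy)-5-methyl-2-(oct-7-en-1-yl)-6-(triisopropylsilyloxy)phenol F4. Homodimerisation by alkene metathesis (second-generation Grubbs catalyst, CH2Cl2, 40 °C) would give 6,6'-[(7E)-tetradec-7-ene-1,14-diyl]bis[4-methoxy-5-(methoxymethoxy)-3-methyl-2-(triisopropylsilyloxy)phenol] F5 (alkene geometry immaterial), and hydrogenation (H2, Pd/C, EtOAc) would return 16.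

Step 2. The ambident oxyallyl anion may alkylate partly at the α-carbon, and statistical mixing over two alkylation events would erode the regio- and geometric purity of the bis(enol ether). The fallback sets out from 3 and returns at 5. Double alkylation of 3 with the lithium acetylide of 3-(methoxymethoxy)prop-1-yne (n-BuLi, THF/DMPU, −78 °C to rt) fixes the carbon skeleton without an ambident nucleophile and would give 1,18-bis(methoxymethoxy)octadeca-2,16-diyne F6. Semihydrogenation (H2, Pd/CaCO3 poisoned with Pb(OAc)2, quinoline) would give (2Z,16Z)-1,18-bis(methoxymethoxy)octadeca-2,16-diene F7. Allyl-to-propenyl ether isomerisation (KOtBu, DMSO, 60 °C), which passes through the same cisoid oxyallyl anion but only has to accept a proton, would return the Z,Z-bis(enol ether) 5.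

**Further compounds**

F1 | step 5 | 6,6'-(tetradecane-1,14-diyl)bis[4-methoxy-5-(methoxymethoxy)-3-methyl-2-(4,4,5,5-tetramethyl-1,3,2-dioxaborolan-2-yl)phenol] | COc1c(C)c(B2OC(C)(C)C(C)(C)O2)c(O)c(CCCCCCCCCCCCCCc2c(O)c(B3OC(C)(C)C(C)(C)O3)c(C)c(OC)c2OCOC)c1OCOC
F2 | step 3 | (1Z)-1-(methoxymethoxy)deca-1,9-diene | COCO/C=C\CCCCCCC=C
F3 | step 3 | pentacarbonyl[(2Z)-1-methoxy-2-(methoxymethoxy)undeca-2,10-dien-1-ylidene]chromium | COC(=[Cr](=C=O)(=C=O)(=C=O)(=C=O)=C=O)/C(OCOC)=C/CCCCCCC=C
F4 | step 3 | 4-methoxy-3-(methoxymethoxy)-5-methyl-2-(oct-7-en-1-yl)-6-(triisopropylsilyloxy)phenol | COc1c(C)c(O[Si](C(C)C)(C(C)C)C(C)C)c(O)c(CCCCCCC=C)c1OCOC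
F5 | step 3 | 6,6'-[(7E)-tetradec-7-ene-1,14-diyl]bis[4-methoxy-5-(methoxymethoxy)-3-methyl-2-(triisopropylsilyloxy)phenol] | COc1c(C)c(O[Si](C(C)C)(C(C)C)C(C)C)c(O)c(CCCCCC/C=C/CCCCCCc2c(O)c(O[Si](C(C)C)(C(C)C)C(C)C)c(C)c(OC)c2OCOC)c1OCOC
F6 | step 2 | 1,18-bis(methoxymethoxy)octadeca-2,16-diyne | COCOCC#CCCCCCCCCCCCCC#CCOCOC
F7 | step 2 | (2Z,16Z)-1,18-bis(methoxymethoxy)octadeca-2,16-diene | COCOC/C=C\CCCCCCCCCCCC/C=C\COCOC
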